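**Strategy**

The seven-membered ring is not cyclised but edited into existence. Daucane C8 with its methyl is disconnected from C7 and C9, which contracts the hydroazulene to a cis-hydrindanone ketol in which C1 (quaternary CH3), C5 (tertiary OH) and C4 (iPr) are set by a Michael–aldol sequence stopped before dehydration. In the key step chloro(methyl)carbene adds to the regiodefined silyl enol ether of that ketol and the chlorocyclopropane opens electrocyclically, inserting C8 as the α-carbon of a 2-methylcycloheptenone: ring, C8–CH3 and C8=C9 arise in one operation. The precursor is bis-silyl ether 13; the feature exploited is the C5(OH)–C6–C7(O)–C8(CH3)=C9 array of the seven-membered ring.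

Key step: step 6

Remark on the chemistry: the strategy text uses daucane numbering (C1 methyl-bearing ring-fusion carbon, C4 isopropyl carbon, C5 hydroxylated ring-fusion carbon, C7 ester carbon, C8=C9 alkene); compound names use indene/azulene numbering. The SMILES is read as the cis-fused (3R,3aS,5R,8aR) isomer, with 3a-OH, 8a-CH3 and 3-iPr on one face and the ester on the other.

**Route**

Step 1
Reactants: 1 2-methylcyclopentan-1-one (racemic); 2 acetone
Product: 4 5-methyl-2-(propan-2-ylidene)cyclopentan-1-one, via aldol carbinol 3 (not isolated)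
Conditions: LDA, THF, −78 °C; 2; AcOH quench; crude 3, TsOH·H2O (cat.), PhMe, reflux (Dean–Stark)
Reagents that add atoms: acetone, CC(C)=O
Why: Directed aldol condensation: the kinetic lithium enolate of 1 (formed at the unsubstituted α-carbon) adds to acetone and the tertiary carbinol 3 is dehydrated under acid to the conjugated enone, no stereocentre of consequence being set (any endocyclic alkene isomer converges in step 2).

Step 2
Reactants: 4 5-methyl-2-(propan-2-ylidene)cyclopentan-1-one
Product: 5 2-methyl-5-(propan-2-yl)cyclopentan-1-one (cis/trans mixture, racemic)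
Conditions: H2 (1 atm), 10% Pd/C, EtOAc, rt
Reagents that add atoms: none
Why: Heterogeneous hydrogenation of the conjugated enone C=C with the ketone left intact; both α-stereocentres are epimerisable and are deliberately left as a mixture, since they are fixed only in steps 3 and 4.

Step 3
Reactants: 5 2-methyl-5-(propan-2-yl)cyclopentan-1-one; 6 (S)-1-phenylethylamine; 7 but-3-en-2-one
Product: 10 (2R)-2-methyl-2-(3-oxobutyl)-5-(propan-2-yl)cyclopentan-1-one (both C5 epimers), via ketimine 8 (not isolated), via adduct ketimine 9 (not isolated)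
Conditions: 6, TsOH·H2O (cat.), PhMe, reflux (Dean–Stark); evaporate; 7, THF, rt; then 10% aq. AcOH, rt
Reagents that add atoms: but-3-en-2-one, CC(=O)C=C
Why: Asymmetric Michael addition of a chiral ketimine through its secondary enamine tautomer (auxiliary-controlled deracemising alkylation, aza-ene-like transition state with internal N–H transfer): reaction should occur at the methyl-bearing α-carbon because the isopropyl-bearing one would have to become a far more congested quaternary centre, and the enone should add to the enamine face anti to the phenyl group of the (S)-auxiliary, which by analogy with 2-methylcycloalkanones sets the (R) quaternary carbon before mild acid hydrolysis releases the ketone and the amine.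

Step 4
Reactants: 10 (2R)-2-methyl-2-(3-oxobutyl)-5-(propan-2-yl)cyclopentan-1-one
Product: 11 (3R,3aS,7aR)-3a-hydroxy-7a-methyl-3-(propan-2-yl)octahydro-5H-inden-5-one
Conditions: KOH (0.1 equiv), MeOH, 0 °C → rt, stopped at the ketol
Reagents that add atoms: none
Why: Intramolecular aldol addition, i.e. the ketol stage of a Robinson annulation stopped before dehydration: the methyl-ketone enolate can reach the ring carbonyl only from the face that carries its own tether, which forces cis fusion (3a-OH cis to 7a-CH3), while the α-isopropyl centre epimerises under the reversible basic conditions so that the ketol with isopropyl anti to the new C–C bond (cis to OH, on the convex face) should be favoured both kinetically and thermodynamically.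

Step 5
Reactants: 11 (3R,3aS,7aR)-3a-hydroxy-7a-methyl-3-(propan-2-yl)octahydro-5H-inden-5-one
Product: 13 (3R,3aS,7aR)-7a-methyl-3-(propan-2-yl)-3a,5-bis[(trimethylsilyl)oxy]-2,3,3a,4,7,7a-hexahydro-1H-indene, via mono-silyl ether 12 (not isolated)
Conditions: N-(trimethylsilyl)imidazole, CH2Cl2, rt; evaporate; then LDA, TMSCl, THF, −78 °C
Reagents that add atoms: N-(trimethylsilyl)imidazole, C[Si](C)(C)n1ccnc1; chlorotrimethylsilane, C[Si](C)(C)Cl
Why: O-silylation followed by kinetic enolate trapping: with the tertiary hydroxyl capped under neutral conditions (no alkoxide, hence no retro-aldol), LDA should remove a C6 proton rather than a neopentyl-type C4 proton next to the fully substituted C3a, and in situ TMSCl fixes this regiochemistry as the C5=C6 silyl enol ether without touching any stereocentre.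

Step 6
Reactants: 13 (3R,3aS,7aR)-7a-methyl-3-(propan-2-yl)-3a,5-bis[(trimethylsilyl)oxy]-2,3,3a,4,7,7a-hexahydro-1H-indene; 14 1,1-dichloroethane
Product: 17 (3R,3aS,8aR)-3a-hydroxy-6,8a-dimethyl-3-(propan-2-yl)-2,3,3a,4,8,8a-hexahydroazulen-5(1H)-one, via chlorocyclopropane 15 (not isolated), via silyl ether enone 16 (not isolated)
Conditions: 14, n-BuLi, Et2O, −40 → −20 °C; then PhMe, Et3N (cat.), 100 °C; then citric acid, MeOH, rt
Reagents that add atoms: 1,1-dichloroethane, CC(Cl)Cl
Why: n-BuLi converts 14 into 1,1-dichloroethyllithium, whose α-elimination delivers chloro(methyl)carbene to the only π bond of 13, the electron-rich C5=C6 silyl enol ether, in a [2+1] cheletropic addition that closes the three-membered ring of 15; on heating, chloride ionises in concert with disrotatory 2π-electrocyclic opening of the old C5–C6 bond (cyclopropyl to allyl cation) and the 2-silyloxyallyl cation loses Me3SiCl, so that the carbene carbon with its methyl is inserted between C5 and C6 and becomes C6 of the azulenone with a C6=C7 double bond (C8 and C8=C9 of the daucane). The closest known reaction type is the halocarbene ring enlargement of cyclic silyl enol ethers to 2-substituted cycloalk-2-enones. The cyclopropane is closed by carbene [2+1] addition, and the seven-membered ring arises not by cyclisation but by electrocyclic expansion of the six-membered ring through cleavage of the bond it shares with that cyclopropane. No stereocentre is created in the product (the three cyclopropane centres of 15 vanish on opening), and C3, C3a and C8a lie outside the reacting array and are carried through unchanged. The step needs regioselectivity (insertion on the C6 side of the carbonyl, not the C4 side), which is secured in advance by the position of the enol ether, and chemoselectivity, which is secured because both oxygens are silylated and no other π bond or acidic hydrogen is present. It also needs chlorine endo (cis to the C4 and C7 ring bonds) for the allowed opening to a cis-cycloheptenyl cation, a position the smaller chlorine should prefer over methyl; mild acidic methanolysis then frees the tertiary hydroxyl of 16.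

Step 7
Reactants: 17 (3R,3aS,8aR)-3a-hydroxy-6,8a-dimethyl-3-(propan-2-yl)-2,3,3a,4,8,8a-hexahydroazulen-5(1H)-one
Product: 18 (3R,3aS,5R,8aR)-6,8a-dimethyl-3-(propan-2-yl)-2,3,4,5,8,8a-hexahydroazulene-3a,5(1H)-diol
Conditions: Me4NBH(OAc)3, MeCN/AcOH (1:1), −20 °C → rt
Reagents that add atoms: none
Why: Hydroxyl-directed 1,2-reduction of a β-hydroxy ketone (Evans–Saksena type): the 3a-hydroxyl exchanges onto boron and delivers hydride intramolecularly to the C5 carbonyl from its own face, so the new secondary hydroxyl should be trans to the 3a-OH (1,3-anti), i.e. (5R), while the acetoxyborohydride should leave the conjugated alkene untouched.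

Step 8
Reactants: 18 (3R,3aS,5R,8aR)-6,8a-dimethyl-3-(propan-2-yl)-2,3,4,5,8,8a-hexahydroazulene-3a,5(1H)-diol; 19 3,4-dimethoxybenzoyl chloride
Product: 20 (3R,3aS,5R,8aR)-3a-hydroxy-6,8a-dimethyl-3-(propan-2-yl)-1,2,3,3a,4,5,8,8a-octahydroazulen-5-yl 3,4-dimethoxybenzoate
Conditions: 19, Et3N, DMAP (cat.), CH2Cl2, 0 °C → rt
Reagents that add atoms: 3,4-dimethoxybenzoyl chloride, COc1ccc(C(Cl)=O)cc1OC
Why: DMAP-catalysed acylation with an acid chloride, selective for the secondary allylic hydroxyl because the tertiary ring-fusion hydroxyl is too hindered to acylate under these conditions; the C5–O bond is not broken, so the (5R) configuration is retained.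

**Compound list**

1 | 2-methylcyclopentan-1-one (racemic) | CC1CCCC1=O | starting material
2 | acetone | CC(C)=O | starting material
3 | 2-(2-hydroxypropan-2-yl)-5-methylcyclopentan-1-one (isomer mixture, not isolated) | CC1CCC(C(C)(C)O)C1=O | intermediate
4 | 5-methyl-2-(propan-2-ylidene)cyclopentan-1-one (racemic) | CC1CCC(=C(C)C)C1=O | intermediate
5 | 2-methyl-5-(propan-2-yl)cyclopentan-1-one (cis/trans mixture, racemic) | CC1CCC(C(C)C)C1=O | intermediate
6 | (S)-1-phenylethylamine | C[C@H](N)c1ccccc1 | starting material
7 | but-3-en-2-one (methyl vinyl ketone) | CC(=O)C=C | starting material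
8 | 2-methyl-N-[(1S)-1-phenylethyl]-5-(propan-2-yl)cyclopentan-1-imine (isomer mixture, not isolated) | CC(C)C1CCC(C)C1=N[C@@H](C)c1ccccc1 | intermediate
9 | 4-[(1R)-1-methyl-2-{[(1S)-1-phenylethyl]imino}-3-(propan-2-yl)cyclopentyl]butan-2-one (not isolated) | CC(=O)CC[C@@]1(C)CCC(C(C)C)C1=N[C@@H](C)c1ccccc1 | intermediate
10 | (2R)-2-methyl-2-(3-oxobutyl)-5-(propan-2-yl)cyclopentan-1-one (both C5 epimers) | CC(=O)CC[C@@]1(C)CCC(C(C)C)C1=O | intermediate
11 | (3R,3aS,7aR)-3a-hydroxy-7a-methyl-3-(propan-2-yl)octahydro-5H-inden-5-one | O=C1C[C@]2(O)[C@@H](C(C)C)CC[C@]2(C)CC1 | intermediate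
12 | (3R,3aS,7aR)-7a-methyl-3-(propan-2-yl)-3a-[(trimethylsilyl)oxy]octahydro-5H-inden-5-one (not isolated) | O=C1C[C@]2(O[Si](C)(C)C)[C@@H](C(C)C)CC[C@]2(C)CC1 | intermediate
13 | (3R,3aS,7aR)-7a-methyl-3-(propan-2-yl)-3a,5-bis[(trimethylsilyl)oxy]-2,3,3a,4,7,7a-hexahydro-1H-indene | C[Si](C)(C)OC1=CC[C@@]2(C)CC[C@H](C(C)C)[C@@]2(O[Si](C)(C)C)C1 | intermediate
14 | 1,1-dichloroethane | CC(Cl)Cl | starting material
15 | 1-chloro-1-methylcyclopropane fused across C5–C6 of 13 (both silyl ethers retained; isomer mixture at the three cyclopropane carbons; not isolated) | C[Si](C)(C)OC12C[C@]3(O[Si](C)(C)C)[C@@H](C(C)C)CC[C@]3(C)CC1C2(C)Cl | intermediate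
16 | (3R,3aS,8aR)-6,8a-dimethyl-3-(propan-2-yl)-3a-[(trimethylsilyl)oxy]-2,3,3a,4,8,8a-hexahydroazulen-5(1H)-one (not isolated) | O=C1C[C@]2(O[Si](C)(C)C)[C@@H](C(C)C)CC[C@]2(C)CC=C1C | intermediate
17 | (3R,3aS,8aR)-3a-hydroxy-6,8a-dimethyl-3-(propan-2-yl)-2,3,3a,4,8,8a-hexahydroazulen-5(1H)-one | O=C1C[C@]2(O)[C@@H](C(C)C)CC[C@]2(C)CC=C1C | intermediate
18 | (3R,3aS,5R,8aR)-6,8a-dimethyl-3-(propan-2-yl)-2,3,4,5,8,8a-hexahydroazulene-3a,5(1H)-diol | O[C@@H]1C[C@]2(O)[C@@H](C(C)C)CC[C@]2(C)CC=C1C | intermediate
19 | 3,4-dimethoxybenzoyl chloride | COc1ccc(C(Cl)=O)cc1OC | starting material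
20 | (3R,3aS,5R,8aR)-3a-hydroxy-6,8a-dimethyl-3-(propan-2-yl)-1,2,3,3a,4,5,8,8a-octahydroazulen-5-yl 3,4-dimethoxybenzoate | COc1ccc(C(=O)O[C@@H]2C[C@]3(O)[C@@H](C(C)C)CC[C@]3(C)CC=C2C)cc1OC | target

**Step count and risks**

Total step count: 8. Longest linear sequence: 8 steps (1 → 20).

Steps most likely to fail:

1. Step 6. The cyclopropane epimer with exo chlorine cannot undergo the allowed ring opening. In addition, 1,2-hydrogen shift of the carbene competes with cyclopropanation, and the β-silyloxy group may be lost by elimination on heating. The fallback sets out from 13. Dibromocarbene (CHBr3, KOt-Bu, pentane, −20 °C → rt) should give the dibromocyclopropane F1, which always carries one endo bromine. Gentle heating in toluene should open it to the silyl ether bromo enone F2, and citric acid in MeOH should free the bromo hydroxy enone F3. Directed reduction as in step 7 should give the bromo diol F4. Suzuki–Miyaura methylation (trimethylboroxine, Pd(dppf)Cl2, K2CO3, dioxane/H2O, 80 °C) comes back to the route at 18.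

2. Step 3. Michael addition may compete through the isopropyl-side enamine, imine formation from the doubly α-branched ketone may be sluggish, and facial selectivity may erode. The fallback sets out from 1, where only one α-carbon is substituted. The same auxiliary Michael sequence with 6 and 7 should pass through the ketimine F5 and the adduct ketimine F6 to (2R)-2-methyl-2-(3-oxobutyl)cyclopentan-1-one F7. Selective ketalisation of the unhindered side-chain ketone (ethylene glycol, PPTS, PhH, Dean–Stark) should give the dioxolane F8. LDA and acetone should give the carbinol F9, MsCl/Et3N (0 °C → reflux) the isopropylidene ketone F10, and H2 over Pd/C the isopropyl ketone F11. Aqueous HCl in THF removes the ketal and comes back to the route at 10.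

3. Step 7. Ligand exchange of the hindered tertiary hydroxyl on boron may be slow, leading to incomplete reduction or undirected hydride addition with poor facial selectivity. The fallback sets out from 17. Chelation-controlled syn reduction (Et2BOMe, NaBH4, THF/MeOH, −78 °C; Narasaka–Prasad) should give the (5S)-diol F12. Mitsunobu esterification with 3,4-dimethoxybenzoic acid (PPh3, DIAD, PhMe, 0 °C → rt) installs the ester with inversion at C5 and comes back to the route at 20.

Further compounds
F1 | step 6 | 1,1-dibromocyclopropane fused across C5–C6 of 13 (both silyl ethers retained; isomer mixture at the ring-fusion cyclopropane carbons) | C[Si](C)(C)OC12C[C@]3(O[Si](C)(C)C)[C@@H](C(C)C)CC[C@]3(C)CC1C2(Br)Br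
F2 | step 6 | (3R,3aS,8aR)-6-bromo-8a-methyl-3-(propan-2-yl)-3a-[(trimethylsilyl)oxy]-2,3,3a,4,8,8a-hexahydroazulen-5(1H)-one | O=C1C[C@]2(O[Si](C)(C)C)[C@@H](C(C)C)CC[C@]2(C)CC=C1Br
F3 | step 6 | (3R,3aS,8aR)-6-bromo-3a-hydroxy-8a-methyl-3-(propan-2-yl)-2,3,3a,4,8,8a-hexahydroazulen-5(1H)-one | O=C1C[C@]2(O)[C@@H](C(C)C)CC[C@]2(C)CC=C1Br
F4 | step 6 | (3R,3aS,5R,8aR)-6-bromo-8a-methyl-3-(propan-2-yl)-2,3,4,5,8,8a-hexahydroazulene-3a,5(1H)-diol | O[C@@H]1C[C@]2(O)[C@@H](C(C)C)CC[C@]2(C)CC=C1Br
F5 | step 3 | 2-methyl-N-[(1S)-1-phenylethyl]cyclopentan-1-imine | CC1CCCC1=N[C@@H](C)c1ccccc1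
F6 | step 3 | 4-[(1R)-1-methyl-2-{[(1S)-1-phenylethyl]imino}cyclopentyl]butan-2-one | CC(=O)CC[C@@]1(C)CCCC1=N[C@@H](C)c1ccccc1
F7 | step 3 | (2R)-2-methyl-2-(3-oxobutyl)cyclopentan-1-one | CC(=O)CC[C@@]1(C)CCCC1=O
F8 | step 3 | (2R)-2-methyl-2-[2-(2-methyl-1,3-dioxolan-2-yl)ethyl]cyclopentan-1-one | CC1(CC[C@@]2(C)CCCC2=O)OCCO1
F9 | step 3 | (2R)-5-(2-hydroxypropan-2-yl)-2-methyl-2-[2-(2-methyl-1,3-dioxolan-2-yl)ethyl]cyclopentan-1-one | CC1(CC[C@@]2(C)CCC(C(C)(C)O)C2=O)OCCO1
F10 | step 3 | (2R)-2-methyl-2-[2-(2-methyl-1,3-dioxolan-2-yl)ethyl]-5-(propan-2-ylidene)cyclopentan-1-one | CC1(CC[C@@]2(C)CCC(=C(C)C)C2=O)OCCO1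
F11 | step 3 | (2R)-2-methyl-2-[2-(2-methyl-1,3-dioxolan-2-yl)ethyl]-5-(propan-2-yl)cyclopentan-1-one | CC1(CC[C@@]2(C)CCC(C(C)C)C2=O)OCCO1
F12 | step 7 | (3R,3aS,5S,8aR)-6,8a-dimethyl-3-(propan-2-yl)-2,3,4,5,8,8a-hexahydroazulene-3a,5(1H)-diol | O[C@H]1C[C@]2(O)[C@@H](C(C)C)CC[C@]2(C)CC=C1C
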